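**Retrosynthetic overview**
1. The C2-symmetric tetraene is cut at its central C(sp2)–C(sp2) bond. This gives two identical (E)-dienylboronates, each made from one ring enol triflate and a two-carbon vinylene bis-boronate.
2. Each oxirane comes from a reagent-controlled epoxidation of a 4-methylpent-3-enyl chain. It is done while the ring alkene is still an electron-poor enol triflate.
3. The side chain and the free carbinol come from reductive opening and Wittig olefination of a cis-fused δ-lactone.
4. Key disconnection: the quaternary C–CH2 bond. A 3-iodopropanoate hung on the carbinol oxygen closes as a radical onto the β-carbon of the 3-methylcyclohexenone. This places carbon syn to oxygen and leaves the regiodefined enolate, which is trapped as the triflate.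
5. Ring order: the carbocycle is bought, the temporary lactone ring forms in the radical step and is opened again, and the oxiranes are formed last. No ring forms in the dimerisation.

Assumption: (S)-Me-CBS, the D-fructose-derived Shi ketone, PhNTf2, isopropyltriphenylphosphonium iodide and (E)-1,2-bis(pinacolboryl)ethene are bought as reagents.

**Step 1**
Reactants: 1 2-methylcyclohex-2-en-1-one
Product: 2 (1R)-2-methylcyclohex-2-en-1-ol
Conditions: (S)-Me-CBS (10 mol %), BH3·SMe2 (0.6 equiv), THF, −20 °C; aq. work-up
Reagents that add atoms: none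
Why: Corey–Bakshi–Shibata reduction, in which the catalyst-bound borane delivers hydride to the ketone face that keeps the larger α-methylvinyl arm away from the B-methyl group, sets the carbinol centre as R (the ring C–OH of the target) and leaves the alkene untouched.

**Step 2**
Reactants: 2 (1R)-2-methylcyclohex-2-en-1-ol; 3 3-iodopropanoic acid
Product: 4 (1R)-2-methylcyclohex-2-en-1-yl 3-iodopropanoate
Conditions: DCC, DMAP (10 mol %), CH2Cl2, 0 °C to rt
Reagents that add atoms: none
Why: Steglich esterification under near-neutral conditions hangs the three-carbon radical precursor on the carbinol oxygen without disturbing the stereocentre or eliminating HI.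

**Step 3**
Reactants: 4 (1R)-2-methylcyclohex-2-en-1-yl 3-iodopropanoate
Product: 5 (1R)-2-methyl-4-oxocyclohex-2-en-1-yl 3-iodopropanoate
Conditions: CrO3, 3,5-dimethylpyrazole, CH2Cl2, −20 °C
Reagents that add atoms: chromium trioxide, O=[Cr](=O)=O
Why: Chromium(VI) allylic oxidation attacks the only unhindered ring allylic CH2, because the acyloxy-bearing allylic C–H is electronically deactivated, and so turns the alkene into the enone acceptor with the stereocentre intact.

**Step 4 (key step)**
Reactants: 5 (1R)-2-methyl-4-oxocyclohex-2-en-1-yl 3-iodopropanoate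
Product: 7 (4aS,8aR)-4a-methyl-2-oxo-3,4,4a,7,8,8a-hexahydro-2H-chromen-6-yl trifluoromethanesulfonate, via diethylboron enolate 6 (not isolated)
Conditions: Et3B (2.5 equiv, slow addition), trace air, PhH (0.01 M), 80 °C; evaporate; t-BuOK, PhNTf2, THF, −78 to 0 °C
Reagents that add atoms: N-phenylbis(trifluoromethanesulfonimide), O=S(=O)(N(c1ccccc1)S(=O)(=O)C(F)(F)F)C(F)(F)F; triethylborane, CCB(CC)CC (its BEt2 group is carried only by 6)
Why: Proposed new method: ethyl radicals from Et3B/O2 abstract iodine from 5 and the primary radical closes 6-exo-trig onto the enone β-carbon (a tethered Giese reaction); because A(1,2) strain with the ring methyl holds the C–O bond pseudoaxial, the four-atom ester tether reaches only the face syn to oxygen, which forms the key C4a–C4 bond, sets the quaternary centre as 4aS in a cis-fused lactone and leaves an enoxyl radical that Et3B captures as the regiodefined boron enolate 6 (releasing the chain-carrying Et•), and alkoxide exchange followed by PhNTf2 then gives the C5=C6 enol triflate; the closest known reaction types are the Et3B-induced radical conjugate addition of alkyl iodides to enones, which ends in boron enolates, and Ueno–Stork temporary-tether radical cyclisations.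

**Step 5**
Reactants: 7 (4aS,8aR)-4a-methyl-2-oxo-3,4,4a,7,8,8a-hexahydro-2H-chromen-6-yl trifluoromethanesulfonate
Product: 9 (3S,4R)-4-hydroxy-3-methyl-3-(4-methylpent-3-en-1-yl)cyclohex-1-en-1-yl trifluoromethanesulfonate, via lactol 8 (not isolated)
Conditions: DIBAL-H (1.1 equiv), CH2Cl2, −78 °C; then i-PrPPh3I/n-BuLi (3 equiv ylide), THF, −78 °C to rt; Rochelle salt
Reagents that add atoms: isopropyltriphenylphosphonium iodide, CC(C)[P+](c1ccccc1)(c1ccccc1)c1ccccc1.[I-]
Why: Partial DIBAL-H reduction of the δ-lactone followed by Wittig olefination of the ring-opened hydroxy aldehyde with the non-stabilised isopropylidene ylide frees the secondary alcohol and completes the 4-methylpent-3-enyl chain, and neither the stereocentres nor the enol triflate are affected.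

**Step 6**
Reactants: 9 (3S,4R)-4-hydroxy-3-methyl-3-(4-methylpent-3-en-1-yl)cyclohex-1-en-1-yl trifluoromethanesulfonate
Product: 10 (3S,4R)-3-{2-[(2R)-3,3-dimethyloxiran-2-yl]ethyl}-4-hydroxy-3-methylcyclohex-1-en-1-yl trifluoromethanesulfonate
Conditions: Shi ketone (D-fructose-derived, 30 mol %), Oxone, K2CO3, Bu4NHSO4, MeCN–DMM/aq. borate–EDTA buffer, 0 °C
Reagents that add atoms: potassium peroxymonosulfate (Oxone), [K+].[O-]S(=O)(=O)OO
Why: Shi asymmetric epoxidation, in which the dioxirane of the D-fructose-derived ketone meets the electron-rich trisubstituted side-chain alkene through the spiro transition state, gives the R oxirane under reagent control, while the electron-poor, neopentyl-flanked enol triflate alkene stays inert.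

**Step 7**
Reactants: 10 (3S,4R)-3-{2-[(2R)-3,3-dimethyloxiran-2-yl]ethyl}-4-hydroxy-3-methylcyclohex-1-en-1-yl trifluoromethanesulfonate
Product: 11 (1R,2S)-2-{2-[(2R)-3,3-dimethyloxiran-2-yl]ethyl}-2-methyl-4-[(E)-2-(4,4,5,5-tetramethyl-1,3,2-dioxaborolan-2-yl)ethenyl]cyclohex-3-en-1-ol
Conditions: (E)-pinBCH=CHBpin (3 equiv), Pd(dppf)Cl2 (5 mol %), K3PO4, THF–H2O, 40 °C
Reagents that add atoms: (E)-1,2-bis(4,4,5,5-tetramethyl-1,3,2-dioxaborolan-2-yl)ethene, CC1(C)OB(/C=C/B2OC(C)(C)C(C)(C)O2)OC1(C)C
Why: Suzuki–Miyaura coupling proceeds with retention at both sp2 carbons, the threefold excess of the bis-boronate stops the reaction after one C–B bond, and the mild aqueous phosphate base spares the oxirane and the alcohol.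

**Step 8**
Reactants: 11 (two equivalents) (1R,2S)-2-{2-[(2R)-3,3-dimethyloxiran-2-yl]ethyl}-2-methyl-4-[(E)-2-(pinacolboryl)ethenyl]cyclohex-3-en-1-ol
Product: 12 (1R,1'R,2S,2'S)-4,4'-[(1E,3E)-buta-1,3-diene-1,4-diyl]bis{2-[2-((2R)-3,3-dimethyloxiran-2-yl)ethyl]-2-methylcyclohex-3-en-1-ol} (target)
Conditions: Pd(OAc)2 (5 mol %), K2CO3, air (1 atm), THF–H2O, rt, dark
Reagents that add atoms: none
Why: Palladium-catalysed oxidative homocoupling of the alkenylboronate (double transmetalation, reductive elimination, reoxidation by O2) joins the two identical halves with retention of both E alkenes, and any minor-enantiomer material ends up in separable heterochiral dimers.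

**Compound list**
1 | 2-methylcyclohex-2-en-1-one | CC1=CCCCC1=O | starting material
2 | (1R)-2-methylcyclohex-2-en-1-ol | CC1=CCCC[C@H]1O | intermediate
3 | 3-iodopropanoic acid | OC(=O)CCI | starting material
4 | (1R)-2-methylcyclohex-2-en-1-yl 3-iodopropanoate | CC1=CCCC[C@H]1OC(=O)CCI | intermediate
5 | (1R)-2-methyl-4-oxocyclohex-2-en-1-yl 3-iodopropanoate | CC1=CC(=O)CC[C@H]1OC(=O)CCI | intermediate
6 | (4aS,8aR)-6-[(diethylboranyl)oxy]-4a-methyl-3,4,4a,7,8,8a-hexahydro-2H-chromen-2-one | O=C1CC[C@@]2(C)C=C(OB(CC)CC)CC[C@H]2O1 | intermediate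
7 | (4aS,8aR)-4a-methyl-2-oxo-3,4,4a,7,8,8a-hexahydro-2H-chromen-6-yl trifluoromethanesulfonate | O=C1CC[C@@]2(C)C=C(OS(=O)(=O)C(F)(F)F)CC[C@H]2O1 | intermediate
8 | (4aS,8aR)-2-hydroxy-4a-methyl-3,4,4a,7,8,8a-hexahydro-2H-chromen-6-yl trifluoromethanesulfonate (lactol, anomer mixture, present as its aluminium alkoxide) | OC1CC[C@@]2(C)C=C(OS(=O)(=O)C(F)(F)F)CC[C@H]2O1 | intermediate
9 | (3S,4R)-4-hydroxy-3-methyl-3-(4-methylpent-3-en-1-yl)cyclohex-1-en-1-yl trifluoromethanesulfonate | CC(C)=CCC[C@@]1(C)C=C(OS(=O)(=O)C(F)(F)F)CC[C@H]1O | intermediate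
10 | (3S,4R)-3-{2-[(2R)-3,3-dimethyloxiran-2-yl]ethyl}-4-hydroxy-3-methylcyclohex-1-en-1-yl trifluoromethanesulfonate | CC1(C)O[C@@H]1CC[C@@]1(C)C=C(OS(=O)(=O)C(F)(F)F)CC[C@H]1O | intermediate
11 | (1R,2S)-2-{2-[(2R)-3,3-dimethyloxiran-2-yl]ethyl}-2-methyl-4-[(E)-2-(pinacolboryl)ethenyl]cyclohex-3-en-1-ol | CC1(C)O[C@@H]1CC[C@@]1(C)C=C(/C=C/B2OC(C)(C)C(C)(C)O2)CC[C@H]1O | intermediate
12 | CNP0229121.4 | CC1(C)O[C@@H]1CC[C@@]1(C)C=C(/C=C/C=C/C2=C[C@](C)(CC[C@H]3OC3(C)C)[C@H](O)CC2)CC[C@H]1O | target

**Total step count:** 8. **Longest linear sequence:** 8 steps (1 → 12).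

**Steps most likely to fail**

*Step 4.* The ester prefers the Z rotamer, in which the radical cannot reach the enone. The 6-exo closure may therefore be slow, and the O-triflation of a boron enolate is untested.
Fallback: set out from 5 and eliminate HI with DBU to give the acrylate (1R)-2-methyl-4-oxocyclohex-2-en-1-yl prop-2-enoate F1. The roles of radical and acceptor are then exchanged. Bu3SnH/AIBN (slow addition, PhH, 80 °C) adds Bu3Sn• reversibly to the enone oxygen. The long-lived allylic O-stannyl ketyl attacks the acrylate terminus through its β-carbon under the same cis constraint. Hydrogen transfer leaves the tin enolate (4aS,8aR)-4a-methyl-6-[(tributylstannyl)oxy]-3,4,4a,7,8,8a-hexahydro-2H-chromen-2-one F2. Treatment with t-BuOK and PhNTf2 converts F2 into 7, where the route is rejoined.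

*Step 3.* Chromium(VI) acts in the presence of a primary iodide and an allylic ester, so low yield or loss of HI is possible.
Fallback: set out from 2 and bring in the iodide only after the oxidation. Silylation (TBSCl, imidazole) gives tert-butyl(dimethyl){[(1R)-2-methylcyclohex-2-en-1-yl]oxy}silane F3. Catalytic allylic oxidation (Rh2(cap)4, t-BuOOH) gives (4R)-4-[(tert-butyldimethylsilyl)oxy]-3-methylcyclohex-2-en-1-one F4. HF·pyridine frees (4R)-4-hydroxy-3-methylcyclohex-2-en-1-one F5. Steglich esterification of F5 with 3 comes back to the route at 5.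

*Step 8.* Protodeboronation may compete, and the tetraene may be oxidised under air.
Fallback: set out from 11 and replace the oxidative homocoupling by a redox-neutral cross-coupling. Half of 11 is iododeboronated with retention (NIS, MeCN, 0 °C) to (1R,2S)-2-{2-[(2R)-3,3-dimethyloxiran-2-yl]ethyl}-4-[(E)-2-iodoethenyl]-2-methylcyclohex-3-en-1-ol F6. F6 is then joined with the other half of 11 under Suzuki–Miyaura conditions (Pd(PPh3)4, K3PO4, degassed THF–H2O, rt), which gives 12 directly.

**Further compounds**
F1 | step 4 | (1R)-2-methyl-4-oxocyclohex-2-en-1-yl prop-2-enoate | CC1=CC(=O)CC[C@H]1OC(=O)C=C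
F2 | step 4 | (4aS,8aR)-4a-methyl-6-[(tributylstannyl)oxy]-3,4,4a,7,8,8a-hexahydro-2H-chromen-2-one | O=C1CC[C@@]2(C)C=C(O[Sn](CCCC)(CCCC)CCCC)CC[C@H]2O1
F3 | step 3 | tert-butyl(dimethyl){[(1R)-2-methylcyclohex-2-en-1-yl]oxy}silane | CC1=CCCC[C@H]1O[Si](C)(C)C(C)(C)C
F4 | step 3 | (4R)-4-[(tert-butyldimethylsilyl)oxy]-3-methylcyclohex-2-en-1-one | CC1=CC(=O)CC[C@H]1O[Si](C)(C)C(C)(C)C
F5 | step 3 | (4R)-4-hydroxy-3-methylcyclohex-2-en-1-one | CC1=CC(=O)CC[C@H]1O
F6 | step 8 | (1R,2S)-2-{2-[(2R)-3,3-dimethyloxiran-2-yl]ethyl}-4-[(E)-2-iodoethenyl]-2-methylcyclohex-3-en-1-ol | CC1(C)O[C@@H]1CC[C@@]1(C)C=C(/C=C/I)CC[C@H]1O
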